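**Retrosynthetic overview**

1. Target 24 ⇐ 22 by selenoxide elimination: the C5 side-chain methylidene is carried as a PhSeCH2 group, so that the cycloaddition partner is a simple enol acetate and not a 1-acetoxy-1,3-diene.
2. 22 ⇐ 14 + 21 by an inverse-electron-demand oxa-Diels–Alder reaction that closes ring A by forming C4a–C5 (with O7–C6) and sets C4a, C5 and C6 from the single stereocentre C1.
3. Enabling feature: ring A is a 2-acetoxy-3,4-dihydro-2H-pyran (acyloxy acetal C6, enol ether O7–C8=C8a). O7=C8–C8a=C4a is therefore the retron of a 1-oxadiene (the formyl-substituted ring-B alkene of 14), and C5–C6(OAc) that of an (E)-enol acetate.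
4. 14 (ring B) ⇐ ring-closing metathesis of a but-3-enoate; side chain by cross-metathesis with methacrolein; C1 by Keck allylation of an enal made from 2-methylidenepropane-1,3-diol.
5. 21 ⇐ 1-methylcyclohexene by ozonolysis, α-methylenation, PhSeH addition, Takai–Utimoto olefination and copper-mediated acetoxylation. Ring order: B (step 6), then A (step 16).

Key step: step 16

Remark on locants: the pyrano[3,4-c]pyran core of the target is numbered C1 (lactone CH–O with the side chain), O2, C3 (lactone C=O), C4 (CH2), C4a, C5 (carries the 6-oxohept-1-en-2-yl group), C6 (acetal with OAc), O7, C8 (=CH–O), C8a. Ring A is C4a–C5–C6–O7–C8–C8a; ring B is C1–O2–C3–C4–C4a–C8a. These locants are also used for the corresponding atoms of 14 and 21.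

Assumption: compounds 19–23 are racemic or epimeric at the side-chain carbon that carries the PhSeCH2 group; this carbon becomes sp2 in step 17, so the mixture converges on one product.

**Route**

Step 1
Reactants: 1 2-methylidenepropane-1,3-diol
Product: 2 2-{[(tert-butyldimethylsilyl)oxy]methyl}prop-2-en-1-ol
Conditions: TBSCl (1 equiv), imidazole, diol in excess, THF, 0 °C
Reagents that add atoms: tert-butyldimethylsilyl chloride, CC(C)(C)[Si](C)(C)Cl
Why: Statistical monosilylation of a symmetric diol (silyl ether formation) with the diol in excess should give mainly the mono-TBS ether; no stereocentre is formed.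

Step 2
Reactants: 2 2-{[(tert-butyldimethylsilyl)oxy]methyl}prop-2-en-1-ol
Product: 3 2-{[(tert-butyldimethylsilyl)oxy]methyl}prop-2-enal
Conditions: MnO2 (activated, excess), CH2Cl2, 20 °C
Reagents that add atoms: none
Why: MnO2 oxidises allylic alcohols selectively to enals (allylic oxidation) and should leave the silyl ether untouched.

Step 3
Reactants: 3 2-{[(tert-butyldimethylsilyl)oxy]methyl}prop-2-enal
Product: 5 (3S)-2-{[(tert-butyldimethylsilyl)oxy]methyl}hexa-1,5-dien-3-ol, via tributylstannyl ether 4 (not isolated)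
Conditions: (S)-BINOL (20 mol %), Ti(OiPr)4 (10 mol %), 4 Å MS, allylSnBu3, CH2Cl2, −20 °C; then aq. NaHCO3
Reagents that add atoms: allyltributylstannane, C=CC[Sn](CCCC)(CCCC)CCCC
Why: Keck asymmetric allylation, in which the chiral BINOL complex of tetravalent titanium should direct allyl transfer from tin to the Si face of the enal carbonyl, setting the carbinol centre (later C1) as S.

Step 4
Reactants: 5 (3S)-2-{[(tert-butyldimethylsilyl)oxy]methyl}hexa-1,5-dien-3-ol; 6 methacrolein
Product: 7 (2E,5S)-6-{[(tert-butyldimethylsilyl)oxy]methyl}-5-hydroxy-2-methylhepta-2,6-dienal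
Conditions: methacrolein (5 equiv), second-generation Hoveyda–Grubbs catalyst (5 mol %), CH2Cl2, 40 °C
Reagents that add atoms: none
Why: Olefin cross-metathesis of the monosubstituted alkene with an electron-poor 1,1-disubstituted partner should give the trisubstituted enal as the E isomer under thermodynamic control, while the hindered 1,1-disubstituted alkene of 5 stays out of the reaction.

Step 5
Reactants: 7 (2E,5S)-6-{[(tert-butyldimethylsilyl)oxy]methyl}-5-hydroxy-2-methylhepta-2,6-dienal; 8 but-3-enoic acid
Product: 9 (3S,5E)-2-{[(tert-butyldimethylsilyl)oxy]methyl}-6-methyl-7-oxohepta-1,5-dien-3-yl but-3-enoate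
Conditions: DCC, DMAP (5 mol %), CH2Cl2, −20 to 0 °C
Reagents that add atoms: none
Why: Steglich esterification in the cold should acylate the secondary alcohol without moving the double bond of the but-3-enoyl group into conjugation.

Step 6
Reactants: 9 (3S,5E)-2-{[(tert-butyldimethylsilyl)oxy]methyl}-6-methyl-7-oxohepta-1,5-dien-3-yl but-3-enoate
Product: 10 (6S)-5-{[(tert-butyldimethylsilyl)oxy]methyl}-6-[(2E)-3-methyl-4-oxobut-2-en-1-yl]-3,6-dihydro-2H-pyran-2-one
Conditions: second-generation Grubbs catalyst (5 mol %), 1,4-benzoquinone (10 mol %), CH2Cl2 (0.005 M), 40 °C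
Reagents that add atoms: none
Why: Ring-closing metathesis of the monosubstituted with the 1,1-disubstituted alkene should close the six-membered β,γ-unsaturated lactone (ring B) and fix the ring-alkene geometry needed for the later s-cis 1-oxadiene, the trisubstituted enal being inert and benzoquinone suppressing alkene migration.

Step 7
Reactants: 10 (6S)-5-{[(tert-butyldimethylsilyl)oxy]methyl}-6-[(2E)-3-methyl-4-oxobut-2-en-1-yl]-3,6-dihydro-2H-pyran-2-one
Product: 11 (6S)-5-{[(tert-butyldimethylsilyl)oxy]methyl}-6-[(2E)-4-hydroxy-3-methylbut-2-en-1-yl]-3,6-dihydro-2H-pyran-2-one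
Conditions: NaBH4, CeCl3·7H2O, MeOH, −78 °C
Reagents that add atoms: none
Why: Luche reduction should reduce the enal 1,2-selectively to the allylic alcohol at a temperature at which the lactone is not attacked.

Step 8
Reactants: 11 (6S)-5-{[(tert-butyldimethylsilyl)oxy]methyl}-6-[(2E)-4-hydroxy-3-methylbut-2-en-1-yl]-3,6-dihydro-2H-pyran-2-one
Product: 12 (6S)-6-[(2E)-4-acetoxy-3-methylbut-2-en-1-yl]-5-{[(tert-butyldimethylsilyl)oxy]methyl}-3,6-dihydro-2H-pyran-2-one
Conditions: Ac2O, pyridine, CH2Cl2, 0 °C
Reagents that add atoms: acetic anhydride, CC(=O)OC(C)=O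
Why: Acetylation of the only free hydroxyl group under weakly basic conditions should install the side-chain acetate without isomerising the β,γ-unsaturated lactone.

Step 9
Reactants: 12 (6S)-6-[(2E)-4-acetoxy-3-methylbut-2-en-1-yl]-5-{[(tert-butyldimethylsilyl)oxy]methyl}-3,6-dihydro-2H-pyran-2-one
Product: 13 (6S)-6-[(2E)-4-acetoxy-3-methylbut-2-en-1-yl]-5-(hydroxymethyl)-3,6-dihydro-2H-pyran-2-one
Conditions: HF·pyridine, THF/pyridine, 0 °C
Reagents that add atoms: none
Why: Fluoride-mediated desilylation under buffered acidic conditions should free the primary allylic alcohol while the acetate and the lactone survive.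

Step 10
Reactants: 13 (6S)-6-[(2E)-4-acetoxy-3-methylbut-2-en-1-yl]-5-(hydroxymethyl)-3,6-dihydro-2H-pyran-2-one
Product: 14 (6S)-6-[(2E)-4-acetoxy-3-methylbut-2-en-1-yl]-5-formyl-3,6-dihydro-2H-pyran-2-one
Conditions: MnO2 (activated, excess), CH2Cl2, 20 °C; filtered and used at once
Reagents that add atoms: none
Why: Allylic oxidation with MnO2 under neutral conditions should give the enal (the 1-oxadiene O7=C8–C8a=C4a) without enolising the acidic C4 methylene, whose deprotonation would open the lactone by β-elimination.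

Step 11
Reactants: 15 1-methylcyclohexene
Product: 17 6-oxoheptanal, via ozonide 16 (not isolated)
Conditions: O3, CH2Cl2, −78 °C; then Me2S, −78 to 20 °C
Reagents that add atoms: ozone, [O-][O+]=O
Why: Ozonolysis with reductive work-up should cleave the ring alkene to the keto-aldehyde.

Step 12
Reactants: 17 6-oxoheptanal
Product: 18 2-methylidene-6-oxoheptanal
Conditions: 37% aq. CH2O, pyrrolidine (10 mol %), propionic acid (10 mol %), iPrOH, 45 °C
Reagents that add atoms: formaldehyde, C=O
Why: Amine-catalysed Mannich condensation with formaldehyde followed by elimination (α-methylenation of an aldehyde) should outrun intramolecular aldol reactions of the keto-aldehyde because formaldehyde is the most reactive electrophile present.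

Step 13
Reactants: 18 2-methylidene-6-oxoheptanal
Product: 19 6-oxo-2-[(phenylselanyl)methyl]heptanal (racemic)
Conditions: PhSeH (1.05 equiv), Et3N (5 mol %), CH2Cl2, 0 °C
Reagents that add atoms: benzeneselenol, [SeH]c1ccccc1
Why: Conjugate addition of the soft selenol to the α-methylidene aldehyde (selena-Michael addition) should be fast and gives the selenide that masks the later exocyclic methylidene group, the new stereocentre being racemic and erased in step 17.

Step 14
Reactants: 19 6-oxo-2-[(phenylselanyl)methyl]heptanal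
Product: 20 2-{(1E)-7-oxo-3-[(phenylselanyl)methyl]oct-1-en-1-yl}-4,4,5,5-tetramethyl-1,3,2-dioxaborolane
Conditions: Cl2CHBpin (2 equiv), CrCl2 (8 equiv), LiI (4 equiv), THF, 20 °C
Reagents that add atoms: 2-(dichloromethyl)-4,4,5,5-tetramethyl-1,3,2-dioxaborolane, ClC(Cl)B1OC(C)(C)C(C)(C)O1
Why: Takai–Utimoto olefination with the geminal dichromium reagent should convert only the aldehyde, not the methyl ketone, into the (E)-alkenyl boronate, the E geometry arising from anti elimination of the β-oxido dichromium adduct.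

Step 15
Reactants: 20 2-{(1E)-7-oxo-3-[(phenylselanyl)methyl]oct-1-en-1-yl}-4,4,5,5-tetramethyl-1,3,2-dioxaborolane
Product: 21 (1E)-7-oxo-3-[(phenylselanyl)methyl]oct-1-en-1-yl acetate
Conditions: Cu(OAc)2 (2.2 equiv), Et3N (4 equiv), 4 Å MS, MeCN, air, 20 °C
Reagents that add atoms: copper diacetate, CC(=O)[O-].CC(=O)[O-].[Cu+2]
Why: Chan–Lam–Evans-type oxidative C–O coupling, in which the alkenyl group is transmetalated to divalent copper acetate and reductive elimination from a trivalent copper acetate transfers acetate, should proceed with retention of the E geometry.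

Step 16
Reactants: 14 (6S)-6-[(2E)-4-acetoxy-3-methylbut-2-en-1-yl]-5-formyl-3,6-dihydro-2H-pyran-2-one; 21 (1E)-7-oxo-3-[(phenylselanyl)methyl]oct-1-en-1-yl acetate
Product: 22 (1S,4aS,5R,6R)-1-[(2E)-4-acetoxy-3-methylbut-2-en-1-yl]-3-oxo-5-[6-oxo-1-(phenylselanyl)heptan-2-yl]-1,3,4,4a,5,6-hexahydropyrano[3,4-c]pyran-6-yl acetate (both epimers at the heptan-2-yl carbon)
Conditions: 21 (3 equiv), Eu(fod)3 (10 mol %; fod = 6,6,7,7,8,8,8-heptafluoro-2,2-dimethyloctane-3,5-dionate), CH2Cl2, 12 kbar, 40 °C
Reagents that add atoms: none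
Why: Concerted but asynchronous inverse-electron-demand oxa-[4+2] cycloaddition in which the 1-oxadiene O7=C8–C8a=C4a of 14, its LUMO lowered by Eu(fod)3, combines with the enol-acetate π bond of 21, the C4a–C5 bond forming ahead of O7–C6. The closest known reaction type is the lanthanide-catalysed or pressure-promoted hetero-Diels–Alder reaction of α,β-unsaturated aldehydes with enol ethers and vinyl esters, which gives 2-alkoxy- and 2-acyloxy-3,4-dihydro-2H-pyrans. Ring A is closed in the [4+2] mode by the bonds C4a–C5 and O7–C6, ring B being present already. C4a is set by attack on the diene face anti to the C1 side chain, which is held pseudoaxial by A(1,2) strain with the formyl group; C5 and C6 follow from suprafacial addition to the (E)-enol acetate with the acetoxy group endo and the branched alkyl group exo, which places the acetoxy group cis to C4 and the C5 substituent trans to it. The step needs regio- and periselectivity: the acetoxy-bearing carbon goes to oxygen because it carries the positive charge in the polarised transition state, and the phenylselanylmethyl mask keeps 21 a simple enol acetate instead of a 1-acetoxy-1,3-diene whose terminal carbon would compete as the nucleophile.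

Step 17
Reactants: 22 (1S,4aS,5R,6R)-1-[(2E)-4-acetoxy-3-methylbut-2-en-1-yl]-3-oxo-5-[6-oxo-1-(phenylselanyl)heptan-2-yl]-1,3,4,4a,5,6-hexahydropyrano[3,4-c]pyran-6-yl acetate
Product: 24 (1S,4aS,5R,6R)-1-[(2E)-4-acetoxy-3-methylbut-2-en-1-yl]-3-oxo-5-(6-oxohept-1-en-2-yl)-1,3,4,4a,5,6-hexahydropyrano[3,4-c]pyran-6-yl acetate, via selenoxide 23 (not isolated)
Conditions: mCPBA (1.05 equiv), CH2Cl2, −78 °C; then Et3N (3 equiv), −78 to 35 °C
Reagents that add atoms: none
Why: Chemoselective oxidation of the selenide to the selenoxide at low temperature followed by thermal syn-elimination (selenoxide elimination), which can only engage the single β-hydrogen on the adjacent side-chain carbon, should unveil the 1,1-disubstituted alkene without touching the four stereocentres.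

**Compound list**

1 | 2-methylidenepropane-1,3-diol | C=C(CO)CO | starting material
2 | 2-{[(tert-butyldimethylsilyl)oxy]methyl}prop-2-en-1-ol | C=C(CO)CO[Si](C)(C)C(C)(C)C | intermediate
3 | 2-{[(tert-butyldimethylsilyl)oxy]methyl}prop-2-enal | C=C(C=O)CO[Si](C)(C)C(C)(C)C | intermediate
4 | tributylstannyl ether of 5 (not isolated) | C=C(CO[Si](C)(C)C(C)(C)C)[C@H](CC=C)O[Sn](CCCC)(CCCC)CCCC | intermediate
5 | (3S)-2-{[(tert-butyldimethylsilyl)oxy]methyl}hexa-1,5-dien-3-ol | C=C(CO[Si](C)(C)C(C)(C)C)[C@H](CC=C)O | intermediate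
6 | methacrolein (2-methylprop-2-enal) | CC(=C)C=O | starting material
7 | (2E,5S)-6-{[(tert-butyldimethylsilyl)oxy]methyl}-5-hydroxy-2-methylhepta-2,6-dienal | C=C(CO[Si](C)(C)C(C)(C)C)[C@H](C/C=C(\C)C=O)O | intermediate
8 | but-3-enoic acid | C=CCC(=O)O | starting material
9 | (3S,5E)-2-{[(tert-butyldimethylsilyl)oxy]methyl}-6-methyl-7-oxohepta-1,5-dien-3-yl but-3-enoate | C=C(CO[Si](C)(C)C(C)(C)C)[C@H](C/C=C(\C)C=O)OC(=O)CC=C | intermediate
10 | (6S)-5-{[(tert-butyldimethylsilyl)oxy]methyl}-6-[(2E)-3-methyl-4-oxobut-2-en-1-yl]-3,6-dihydro-2H-pyran-2-one | O=C1CC=C(CO[Si](C)(C)C(C)(C)C)[C@H](C/C=C(\C)C=O)O1 | intermediate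
11 | (6S)-5-{[(tert-butyldimethylsilyl)oxy]methyl}-6-[(2E)-4-hydroxy-3-methylbut-2-en-1-yl]-3,6-dihydro-2H-pyran-2-one | O=C1CC=C(CO[Si](C)(C)C(C)(C)C)[C@H](C/C=C(\C)CO)O1 | intermediate
12 | (6S)-6-[(2E)-4-acetoxy-3-methylbut-2-en-1-yl]-5-{[(tert-butyldimethylsilyl)oxy]methyl}-3,6-dihydro-2H-pyran-2-one | O=C1CC=C(CO[Si](C)(C)C(C)(C)C)[C@H](C/C=C(\C)COC(C)=O)O1 | intermediate
13 | (6S)-6-[(2E)-4-acetoxy-3-methylbut-2-en-1-yl]-5-(hydroxymethyl)-3,6-dihydro-2H-pyran-2-one | O=C1CC=C(CO)[C@H](C/C=C(\C)COC(C)=O)O1 | intermediate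
14 | (6S)-6-[(2E)-4-acetoxy-3-methylbut-2-en-1-yl]-5-formyl-3,6-dihydro-2H-pyran-2-one | O=C1CC=C(C=O)[C@H](C/C=C(\C)COC(C)=O)O1 | intermediate
15 | 1-methylcyclohexene | CC1=CCCCC1 | starting material
16 | 1-methyl-7,8,9-trioxabicyclo[4.2.1]nonane (secondary ozonide, not isolated) | CC12CCCCC(OO1)O2 | intermediate
17 | 6-oxoheptanal | CC(=O)CCCCC=O | intermediate
18 | 2-methylidene-6-oxoheptanal | CC(=O)CCCC(=C)C=O | intermediate
19 | 6-oxo-2-[(phenylselanyl)methyl]heptanal (racemic) | CC(=O)CCCC(C[Se]c1ccccc1)C=O | intermediate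
20 | 2-{(1E)-7-oxo-3-[(phenylselanyl)methyl]oct-1-en-1-yl}-4,4,5,5-tetramethyl-1,3,2-dioxaborolane (racemic) | CC(=O)CCCC(C[Se]c1ccccc1)/C=C/B1OC(C)(C)C(C)(C)O1 | intermediate
21 | (1E)-7-oxo-3-[(phenylselanyl)methyl]oct-1-en-1-yl acetate (racemic) | CC(=O)CCCC(C[Se]c1ccccc1)/C=C/OC(C)=O | intermediate
22 | (1S,4aS,5R,6R)-1-[(2E)-4-acetoxy-3-methylbut-2-en-1-yl]-3-oxo-5-[6-oxo-1-(phenylselanyl)heptan-2-yl]-1,3,4,4a,5,6-hexahydropyrano[3,4-c]pyran-6-yl acetate (both epimers at the heptan-2-yl carbon) | CC(=O)CCCC(C[Se]c1ccccc1)[C@@H]1[C@@H](OC(C)=O)OC=C2[C@H](C/C=C(\C)COC(C)=O)OC(=O)C[C@H]21 | intermediate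
23 | selenoxide of 22 (not isolated) | CC(=O)CCCC(C[Se](=O)c1ccccc1)[C@@H]1[C@@H](OC(C)=O)OC=C2[C@H](C/C=C(\C)COC(C)=O)OC(=O)C[C@H]21 | intermediate
24 | (1S,4aS,5R,6R)-1-[(2E)-4-acetoxy-3-methylbut-2-en-1-yl]-3-oxo-5-(6-oxohept-1-en-2-yl)-1,3,4,4a,5,6-hexahydropyrano[3,4-c]pyran-6-yl acetate (CNP0120157.1) | C=C(CCCC(C)=O)[C@@H]1[C@@H](OC(C)=O)OC=C2[C@H](C/C=C(\C)COC(C)=O)OC(=O)C[C@H]21 | target

**Step count and risks**

Total step count: 17. Longest linear sequence: 12 steps (steps 1–10, 16 and 17); the dienophile branch is steps 11–15.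

Steps most likely to fail:

1. Step 16 (cycloaddition). The enol acetate may be too weak a 2π donor for the trisubstituted 1-oxadiene, so that cycloaddition is outrun by enolisation and ring opening of 14, or endo/exo control may be incomplete. The fallback sets out from 20 and comes back at 22. Copper diacetate/Et3N-mediated coupling of 20 with 2-(trimethylsilyl)ethanol should give the more electron-rich (E)-2-(trimethylsilyl)ethyl enol ether F1. Its Eu(fod)3-catalysed cycloaddition with 14 at ambient pressure, a well-precedented enol ether case, should give the 2-(trimethylsilyl)ethyl acetal cycloadduct F2 with the same facial and endo preferences. Treatment of F2 with BF3·OEt2 and Ac2O at −40 °C should then exchange the 2-(trimethylsilyl)ethoxy group for acetate with loss of ethylene, the acetate entering trans to the C5 substituent, to give 22.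

2. Step 17 (unmasking of the methylidene group). The peracid, or the benzeneselenenic acid released, may attack the ring-A enol ether C8=C8a, and the primary selenoxide may eliminate sluggishly. The fallback sets out from 18 and comes back at 24, using a sulfoxide pyrolysis instead. Thia-Michael addition of thiophenol to 18 should give the sulfide aldehyde F3. Takai–Utimoto olefination as in step 14 should give the (E)-alkenyl boronate F4, and copper diacetate-mediated acetoxylation as in step 15 the (E)-enol acetate F5. Cycloaddition with 14 as in step 16 should give the sulfide cycloadduct F6. NaIO4 in aqueous methanol should oxidise only sulfur, giving the sulfoxide F7. Heating F7 in toluene at 110 °C with NaHCO3 and P(OMe)3 as sulfenic acid trap should give 24 by thermal syn-elimination.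

3. Step 15 (C–O coupling). Acetate transfer at copper may lose to protodeboronation or oxidative homocoupling of the alkenyl boronate, or the selenide may bind copper and stop the reaction. The fallback sets out from 20 and comes back at 21. KHF2 in aqueous methanol should convert 20 into the potassium alkenyltrifluoroborate F8, a more robust transmetalation partner. Coupling of F8 with acetic acid under catalytic copper diacetate, DMAP, 4 Å MS and O2 in CH2Cl2 (a catalytic, non-decarboxylative carboxylate coupling) should give 21 with retention of the E geometry.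

**Further compounds**

F1 | step 16 | (1E)-8-(phenylselanyl-methyl-bearing) enol ether: 6-[(phenylselanyl)methyl]-8-[2-(trimethylsilyl)ethoxy]oct-7-en-2-one, E isomer | CC(=O)CCCC(C[Se]c1ccccc1)/C=C/OCC[Si](C)(C)C
F2 | step 16 | analogue of 22 with a 2-(trimethylsilyl)ethoxy group in place of the C6 acetoxy group, same spatial arrangement at C1, C4a, C5 and C6 | CC(=O)CCCC(C[Se]c1ccccc1)[C@@H]1[C@@H](OCC[Si](C)(C)C)OC=C2[C@H](C/C=C(\C)COC(C)=O)OC(=O)C[C@H]21
F3 | step 17 | 6-oxo-2-[(phenylsulfanyl)methyl]heptanal (racemic) | CC(=O)CCCC(CSc1ccccc1)C=O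
F4 | step 17 | 2-{(1E)-7-oxo-3-[(phenylsulfanyl)methyl]oct-1-en-1-yl}-4,4,5,5-tetramethyl-1,3,2-dioxaborolane | CC(=O)CCCC(CSc1ccccc1)/C=C/B1OC(C)(C)C(C)(C)O1
F5 | step 17 | (1E)-7-oxo-3-[(phenylsulfanyl)methyl]oct-1-en-1-yl acetate | CC(=O)CCCC(CSc1ccccc1)/C=C/OC(C)=O
F6 | step 17 | phenylsulfanyl analogue of 22 | CC(=O)CCCC(CSc1ccccc1)[C@@H]1[C@@H](OC(C)=O)OC=C2[C@H](C/C=C(\C)COC(C)=O)OC(=O)C[C@H]21
F7 | step 17 | sulfoxide of F6 | CC(=O)CCCC(CS(=O)c1ccccc1)[C@@H]1[C@@H](OC(C)=O)OC=C2[C@H](C/C=C(\C)COC(C)=O)OC(=O)C[C@H]21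
F8 | step 15 | potassium trifluoro{(1E)-7-oxo-3-[(phenylselanyl)methyl]oct-1-en-1-yl}borate | [K+].CC(=O)CCCC(C[Se]c1ccccc1)/C=C/[B-](F)(F)F
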